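Target 33 ⇐ hydroxy acetate 31 by C16–O bond formation, closing the oxepane (O, C16, C15, C14, C1, C2, C3) last. Enabling feature: C2 (carrying the tertiary C3–OH) and C15 (carrying C16) are trans-diequatorial neighbours on the cyclohexane bond C1–C14, so O(C3) and C16 sit 1,6 to each other on the convex face of the cis-fused oxolane/cyclohexane.
31 ⇐ tricyclic cycloadduct 20: C12 methyl by α-methylenation and face-selective hydrogenation, C11 oxygen by hydride reduction, C15/C16 by methylenation and hydroboration.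
20 ⇐ oxonene 18 by soft enolisation to a 2-silyloxy diene and intramolecular Diels–Alder reaction, which closes the cyclohexene and the oxolane together.
Oxonene 11 ⇐ acyclic diene 10 by ring-closing metathesis; C2 from an Evans glycolate aldol, C3 from a chelation-controlled Grignard addition, C9 from asymmetric methallylation of aldehyde 1.
Ring order: oxonene (step 9), cyclohexene + oxolane (step 17), oxepane (step 26).

Key step: step 26

Remark (numbering): locants C1–C20 in names are those of the target skeleton: cyclohexane C1, C10–C14 (C11 OAc, C12 methyl C20); oxolane C1, C2, O, C9, C10; oxonene O, C2–C9 (C3 methyl C18, C6=C7, C7 methyl C19); C15 carries methyl C17 and C16.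
Assumption: the borane made from (−)-Ipc2BOMe is taken to deliver the (S)-carbinol from aldehyde 1, as it does with other unbranched aldehydes; the antipodal reagent would be used otherwise.

Step 1
Reactants: 1 3-[(tert-butyldimethylsilyl)oxy]propanal
Product: 2 (S)-1-[(tert-butyldimethylsilyl)oxy]-5-methylhex-5-en-3-ol
Conditions: (−)-Ipc2BOMe, 2-methylallylMgCl, Et2O, −78 °C to rt; then 1, −78 °C; NaOH, H2O2
Reagents that add atoms: 2-methylallylmagnesium chloride, C=C(C)C[Mg]Cl
Why: Brown asymmetric methallylboration; the chair transition state of the diisopinocampheylborane differentiates the aldehyde faces and should set C9 as (S).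

Step 2
Reactants: 2 (S)-1-[(tert-butyldimethylsilyl)oxy]-5-methylhex-5-en-3-ol
Product: 3 2-{[(S)-1-(TBSO)-5-methylhex-5-en-3-yl]oxy}acetic acid
Conditions: NaH (2.5 equiv), BrCH2CO2H, THF/DMF, 0 °C to rt; acidic work-up
Reagents that add atoms: bromoacetic acid, OC(=O)CBr
Why: Williamson O-alkylation of the sodium alkoxide with the bromoacetate anion; no stereocentre is touched and the silyl ether is stable to the base.

Step 3
Reactants: 3 2-{[(S)-1-(TBSO)-5-methylhex-5-en-3-yl]oxy}acetic acid
Product: 5 (R)-4-benzyl-3-(2-{[(S)-1-(TBSO)-5-methylhex-5-en-3-yl]oxy}acetyl)oxazolidin-2-one, via mixed pivalic anhydride 4 (not isolated)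
Conditions: PivCl, Et3N, THF, −20 °C; then (R)-4-benzyl-2-oxazolidinone, LiCl, rt
Reagents that add atoms: (R)-4-benzyl-2-oxazolidinone, O=C1N[C@H](Cc2ccccc2)CO1
Why: N-acylation of the oxazolidinone by the mixed anhydride (LiCl/Et3N activation) installs the Evans auxiliary; the hindered pivaloyl carbonyl is not attacked.

Step 4
Reactants: 5 glycolyl imide
Product: 6 (R)-4-benzyl-3-[(2R,3S)-3-hydroxy-2-{[(S)-1-(TBSO)-5-methylhex-5-en-3-yl]oxy}butanoyl]oxazolidin-2-one
Conditions: Bu2BOTf, i-Pr2NEt, CH2Cl2, −78 to 0 °C; MeCHO, −78 °C; pH 7 buffer, MeOH, H2O2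
Reagents that add atoms: acetaldehyde, CC=O
Why: Evans boron glycolate aldol; the (Z)-boron enolate reacts through a chair transition state with the auxiliary benzyl group shielding one face, which sets C2 (syn adduct), while the C3 carbinol configuration is erased in step 7.

Step 5
Reactants: 6 syn-aldol imide
Product: 7 (2S,3S)-2-{[(S)-1-(TBSO)-5-methylhex-5-en-3-yl]oxy}butane-1,3-diol
Conditions: LiBH4, MeOH (1 equiv), THF, 0 °C
Reagents that add atoms: none
Why: Reductive cleavage of the imide by borohydride releases the auxiliary and gives the C1 primary alcohol; alkene and silyl ether are inert.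

Step 6
Reactants: 7 1,3-diol
Product: 8 (2S,3S)-4-(TBDPSO)-3-{[(S)-1-(TBSO)-5-methylhex-5-en-3-yl]oxy}butan-2-ol
Conditions: TBDPSCl, imidazole, CH2Cl2, 0 °C
Reagents that add atoms: tert-butyl(chloro)diphenylsilane, CC(C)(C)[Si](Cl)(c1ccccc1)c1ccccc1
Why: Sterically controlled silylation; the bulky chlorosilane reacts only with the primary C1 hydroxyl.

Step 7
Reactants: 8 secondary alcohol
Product: 9 (S)-4-(TBDPSO)-3-{[(S)-1-(TBSO)-5-methylhex-5-en-3-yl]oxy}butan-2-one
Conditions: Dess–Martin periodinane, NaHCO3, CH2Cl2, 0 °C to rt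
Reagents that add atoms: none
Why: Dess–Martin oxidation to the methyl ketone under buffered, non-basic conditions should keep the α-alkoxy stereocentre C2.

Step 8
Reactants: 9 α-alkoxy methyl ketone
Product: 10 (2S,3S)-1-(TBDPSO)-3-methyl-2-{[(S)-1-(TBSO)-5-methylhex-5-en-3-yl]oxy}hept-6-en-3-ol
Conditions: but-3-enylMgBr, CH2Cl2/Et2O, −78 °C
Reagents that add atoms: but-3-en-1-ylmagnesium bromide, C=CCC[Mg]Br
Why: Cram-chelate Grignard addition; magnesium bridges the ketone oxygen and the C2 ether oxygen and the butenyl group attacks the face anti to the C1 arm, which sets the tertiary carbinol C3 (S).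

Step 9
Reactants: 10 acyclic diene
Product: 11 (2S,3S,9S,Z)-2-[(TBDPSO)methyl]-9-[2-(TBSO)ethyl]-3,7-dimethyl-2,3,4,5,8,9-hexahydrooxonin-3-ol
Conditions: Grubbs II (10 mol%), CH2Cl2 (2 mM), 40 °C
Reagents that add atoms: none
Why: Ring-closing metathesis; the gauche C2–O/C3–O arrangement preorganises the two alkenes, the nine-membered ring can only hold the Z-alkene, and ethene is lost.

Step 10
Reactants: 11 bis-silylated oxonene
Product: 12 oxonene with free C11–OH (9-(2-hydroxyethyl); C1 OTBDPS, C3 OH)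
Conditions: CSA (10 mol%), MeOH/CH2Cl2, 0 °C
Reagents that add atoms: none
Why: Acid-catalysed methanolysis cleaves the primary TBS ether far faster than the TBDPS ether.

Step 11
Reactants: 12 primary alcohol
Product: 13 oxonene C11 aldehyde (9-(2-oxoethyl))
Conditions: Dess–Martin periodinane, NaHCO3, CH2Cl2, 0 °C
Reagents that add atoms: none
Why: Dess–Martin oxidation stops at the aldehyde; the tertiary alcohol cannot be oxidised and the buffer prevents β-elimination of the C9 oxygen.

Step 12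
Reactants: 13 aldehyde
Product: 14 oxonene vinyl carbinol (9-(2-hydroxybut-3-enyl), both C11 epimers)
Conditions: vinylMgBr (2.5 equiv), THF, −78 °C
Reagents that add atoms: vinylmagnesium bromide, C=C[Mg]Br
Why: Grignard 1,2-addition; both C11 epimers are carried on because C11 becomes sp2 in step 16.

Step 13
Reactants: 14 vinyl carbinol
Product: 15 oxonene triol (C1–OH, C3–OH, C11–OH)
Conditions: TBAF, THF, 0 °C to rt; NH4Cl work-up
Reagents that add atoms: none
Why: Fluoride desilylation, driven by the Si–F bond, frees the C1 hydroxyl.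

Step 14
Reactants: 15 triol
Product: 16 oxonene C1 aldehyde (2-formyl)
Conditions: TEMPO (10 mol%), PhI(OAc)2, CH2Cl2, rt
Reagents that add atoms: none
Why: Oxoammonium (TEMPO) oxidation is selective for the primary alcohol over the secondary allylic and tertiary ones.

Step 15
Reactants: 16 aldehyde
Product: 17 (E)-Weinreb enamide (C1=C14) with free C3–OH and C11–OH
Conditions: Ph3P=CHC(O)N(OMe)Me, CH2Cl2, 40 °C
Reagents that add atoms: N-methoxy-N-methyl-2-(triphenylphosphoranylidene)acetamide, CON(C)C(=O)C=P(c1ccccc1)(c1ccccc1)c1ccccc1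
Why: Wittig olefination with a stabilised ylide gives the (E)-alkene that becomes the dienophile; the neutral conditions avoid epimerisation of C2.

Step 16
Reactants: 17 allylic alcohol
Product: 18 oxonene vinyl ketone (C11=O, C12=C13) with (E)-enamide
Conditions: Dess–Martin periodinane, NaHCO3, CH2Cl2, 0 °C
Reagents that add atoms: none
Why: Dess–Martin oxidation of the allylic alcohol to the enone; the tertiary alcohol and the amide are inert.

Step 17
Reactants: 18 vinyl ketone
Product: 20 tricyclic cycloadduct (C11 OTBS enol ether C11=C12, C14 CON(OMe)Me, C3 OTBS), via silyloxy diene 19 (not isolated)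
Conditions: TBSOTf (2.5 equiv), Et3N, CH2Cl2, −78 to 0 °C; then PhMe, 60 °C
Reagents that add atoms: tert-butyldimethylsilyl trifluoromethanesulfonate, CC(C)(C)[Si](C)(C)OS(=O)(=O)C(F)(F)F
Why: Soft enolisation gives the (Z)-2-silyloxy diene (and silylates C3–OH), and the intramolecular Diels–Alder reaction through the exo transition state enforced by the cis-2,9-disubstituted oxonene should set C1, C10 and C14: C2/C15 trans from the (E)-dienophile, cis ring fusion with H1/H2 and H10/H9 trans because the two arms can only meet on the face away from C3 and C8.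

Step 18
Reactants: 20 silyl enol ether
Product: 23 12-methylene-11-ketone, via Mannich base 21 (not isolated), via ammonium iodide 22 (not isolated)
Conditions: CH2=NMe2+ I−, CH2Cl2, rt; MeI; NaHCO3 (aq), CH2Cl2
Reagents that add atoms: N,N-dimethylmethyleneiminium iodide (Eschenmoser's salt), C=[N+](C)C.[I-]
Why: Eschenmoser methylenation; the silyl enol ether attacks the iminium ion regiospecifically at C12 (Mannich reaction) and Hofmann-type elimination of the quaternised amine gives the α-methylene ketone.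

Step 19
Reactants: 23 α-methylene ketone
Product: 24 12-methyl-11-ketone (methyl syn to the C10–C9 bond)
Conditions: H2 (1 atm), RhCl(PPh3)3 (10 mol%), benzene, rt
Reagents that add atoms: none
Why: Homogeneous hydrogenation with Wilkinson's catalyst reduces only the 1,1-disubstituted conjugated alkene; the axial C10–C9 bond blocks the upper face, so hydrogen should add to C12 from below and leave the methyl syn to C9.

Step 20
Reactants: 24 ketone
Product: 25 11-alcohol (OH cis to the C12 methyl and to C9)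
Conditions: NaBH4, MeOH, −20 °C
Reagents that add atoms: none
Why: Hydride adds to C11 from the open face anti to the two flanking substituents (C9 and the C12 methyl), giving the all-cis alcohol; the Weinreb amide is not reduced by NaBH4.

Step 21
Reactants: 25 Weinreb amide
Product: 26 14-acetyl compound (C15 methyl ketone)
Conditions: MeMgBr (3 equiv), THF, −20 to 0 °C
Reagents that add atoms: methylmagnesium bromide, C[Mg]Br
Why: Weinreb ketone synthesis; the chelated tetrahedral intermediate stops at the methyl ketone, and the trans-diequatorial C14 configuration is the thermodynamic one.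

Step 22
Reactants: 26 methyl ketone
Product: 27 14-isopropenyl compound (C15=C16)
Conditions: Ph3PCH3Br, KOt-Bu (excess), THF, 0 °C to rt
Reagents that add atoms: methyltriphenylphosphonium bromide, C[P+](c1ccccc1)(c1ccccc1)c1ccccc1.[Br-]
Why: Wittig methylenation of the ketone; the free C11 alkoxide and the silyl ether are tolerated.

Step 23
Reactants: 27 11-alcohol
Product: 28 11-acetate
Conditions: Ac2O, DMAP (cat.), pyridine, CH2Cl2, rt
Reagents that add atoms: acetic anhydride, CC(=O)OC(C)=O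
Why: DMAP-catalysed acetylation of the only free hydroxyl.

Step 24
Reactants: 28 isopropenyl acetate
Product: 30 C16 primary alcohol (15R; C3 OTBS, 11-OAc), via alkylborane 29 (not isolated)
Conditions: 9-BBN, THF, 0 °C to rt; then pH 7 buffer, H2O2, 0 °C
Reagents that add atoms: hydrogen peroxide, OO
Why: Anti-Markovnikov hydroboration–oxidation with 9-BBN, selective for the 1,1-disubstituted alkene over the trisubstituted C6=C7; with H14 eclipsing the alkene (minimised allylic strain) boron should add on the face anti to the C1 branch, setting C15 (R).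

Step 25
Reactants: 30 tertiary silyl ether
Product: 31 hydroxy acetate diol (C16–OH, C3–OH, 11-OAc)
Conditions: HF·pyridine, pyridine/THF, 0 °C to rt
Reagents that add atoms: none
Why: Buffered fluoride desilylation frees the tertiary C3 hydroxyl; acetate and the trisubstituted alkene survive.

Step 26
Reactants: 31 hydroxy acetate diol
Product: 33 target, via primary triflate 32 (not isolated)
Conditions: Tf2O (1.1 equiv), 2,6-lutidine (3 equiv), CH2Cl2, −78 °C to rt
Reagents that add atoms: none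
Why: The primary C16 hydroxyl is triflated selectively at −78 °C, and on warming the tertiary C3 hydroxyl displaces triflate by SN2 (intramolecular Williamson etherification; closest known type: hydroxy-triflate cycloetherification with hindered alcohols). The oxepane closes in the 7-exo-tet mode. No stereocentre is formed or touched, because the only bond made is C16–O at an unsubstituted methylene, so C3 and C15 keep their configuration. Closure should be fast because C2 and C15 are trans-diequatorial on C1–C14 of the chair cyclohexane, which holds O(C3) and C16 within bonding distance on the convex face. The step needs O(C3) to win over E2 loss of triflate, the acetate carbonyl and the C6=C7 π-bond; the 1,6-preorganisation and the non-nucleophilic base 2,6-lutidine, which also buffers triflic acid, should secure this.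

Compound list
1 | 3-[(tert-butyldimethylsilyl)oxy]propanal | O=CCCO[Si](C)(C)C(C)(C)C | starting material
2 | (S)-1-[(tert-butyldimethylsilyl)oxy]-5-methylhex-5-en-3-ol | C=C(C)C[C@H](O)CCO[Si](C)(C)C(C)(C)C | intermediate
3 | 2-{[(S)-1-(TBSO)-5-methylhex-5-en-3-yl]oxy}acetic acid | C=C(C)C[C@H](OCC(=O)O)CCO[Si](C)(C)C(C)(C)C | intermediate
4 | mixed anhydride of 3 with pivalic acid | C=C(C)C[C@H](OCC(=O)OC(=O)C(C)(C)C)CCO[Si](C)(C)C(C)(C)C | intermediate
5 | (R)-4-benzyl-3-(2-{[(S)-1-(TBSO)-5-methylhex-5-en-3-yl]oxy}acetyl)oxazolidin-2-one | C=C(C)C[C@H](OCC(=O)N1[C@H](Cc2ccccc2)COC1=O)CCO[Si](C)(C)C(C)(C)C | intermediate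
6 | (R)-4-benzyl-3-[(2R,3S)-3-hydroxy-2-{[(S)-1-(TBSO)-5-methylhex-5-en-3-yl]oxy}butanoyl]oxazolidin-2-one | C=C(C)C[C@H](O[C@@H](C(=O)N1[C@H](Cc2ccccc2)COC1=O)[C@H](C)O)CCO[Si](C)(C)C(C)(C)C | intermediate
7 | (2S,3S)-2-{[(S)-1-(TBSO)-5-methylhex-5-en-3-yl]oxy}butane-1,3-diol | C=C(C)C[C@H](O[C@@H](CO)[C@H](C)O)CCO[Si](C)(C)C(C)(C)C | intermediate
8 | (2S,3S)-4-(TBDPSO)-3-{[(S)-1-(TBSO)-5-methylhex-5-en-3-yl]oxy}butan-2-ol | C=C(C)C[C@H](O[C@@H](CO[Si](c1ccccc1)(c1ccccc1)C(C)(C)C)[C@H](C)O)CCO[Si](C)(C)C(C)(C)C | intermediate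
9 | (S)-4-(TBDPSO)-3-{[(S)-1-(TBSO)-5-methylhex-5-en-3-yl]oxy}butan-2-one | C=C(C)C[C@H](O[C@@H](CO[Si](c1ccccc1)(c1ccccc1)C(C)(C)C)C(C)=O)CCO[Si](C)(C)C(C)(C)C | intermediate
10 | (2S,3S)-1-(TBDPSO)-3-methyl-2-{[(S)-1-(TBSO)-5-methylhex-5-en-3-yl]oxy}hept-6-en-3-ol | C=C(C)C[C@H](O[C@@H](CO[Si](c1ccccc1)(c1ccccc1)C(C)(C)C)[C@@](C)(O)CCC=C)CCO[Si](C)(C)C(C)(C)C | intermediate
11 | (2S,3S,9S,Z)-2-[(TBDPSO)methyl]-9-[2-(TBSO)ethyl]-3,7-dimethyl-2,3,4,5,8,9-hexahydrooxonin-3-ol | CC(C)(C)[Si](c1ccccc1)(c1ccccc1)OC[C@@H]2O[C@H](CCO[Si](C)(C)C(C)(C)C)C/C(C)=C\CC[C@]2(C)O | intermediate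
12 | oxonene 11 with the C11 silyl ether cleaved (9-(2-hydroxyethyl)) | CC(C)(C)[Si](c1ccccc1)(c1ccccc1)OC[C@@H]2O[C@H](CCO)C/C(C)=C\CC[C@]2(C)O | intermediate
13 | oxonene C11 aldehyde (9-(2-oxoethyl)) | CC(C)(C)[Si](c1ccccc1)(c1ccccc1)OC[C@@H]2O[C@H](CC=O)C/C(C)=C\CC[C@]2(C)O | intermediate
14 | oxonene vinyl carbinol (9-(2-hydroxybut-3-enyl), C11 epimers) | CC(C)(C)[Si](c1ccccc1)(c1ccccc1)OC[C@@H]2O[C@H](CC(O)C=C)C/C(C)=C\CC[C@]2(C)O | intermediate
15 | oxonene triol (2-hydroxymethyl, 3-ol, 9-(2-hydroxybut-3-enyl)) | OC[C@@H]1O[C@H](CC(O)C=C)C/C(C)=C\CC[C@]1(C)O | intermediate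
16 | oxonene C1 aldehyde (2-formyl) | O=C[C@@H]1O[C@H](CC(O)C=C)C/C(C)=C\CC[C@]1(C)O | intermediate
17 | (E)-Weinreb enamide at C2 (C1=C14), 9-(2-hydroxybut-3-enyl) | CON(C)C(=O)/C=C/[C@@H]1O[C@H](CC(O)C=C)C/C(C)=C\CC[C@]1(C)O | intermediate
18 | oxonene vinyl ketone (9-(2-oxobut-3-enyl)) with (E)-enamide | CON(C)C(=O)/C=C/[C@@H]1O[C@H](CC(=O)C=C)C/C(C)=C\CC[C@]1(C)O | intermediate
19 | (Z)-2-(TBSO)-buta-1,3-dienyl oxonene with (E)-enamide, C3 OTBS | CON(C)C(=O)/C=C/[C@@H]1O[C@H](/C=C(O[Si](C)(C)C(C)(C)C)/C=C)C/C(C)=C\CC[C@]1(C)O[Si](C)(C)C(C)(C)C | intermediate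
20 | tricyclic cycloadduct: C11 OTBS enol ether (C11=C12), C14 CON(OMe)Me, C3 OTBS | CON(C)C(=O)[C@@H]1CC=C(O[Si](C)(C)C(C)(C)C)[C@@H]2[C@H]1[C@@H]3O[C@H]2C/C(C)=C\CC[C@]3(C)O[Si](C)(C)C(C)(C)C | intermediate
21 | Mannich base: 12-(dimethylaminomethyl)-11-ketone (C12 epimers) | CON(C)C(=O)[C@@H]1CC(CN(C)C)C(=O)[C@@H]2[C@H]1[C@@H]3O[C@H]2C/C(C)=C\CC[C@]3(C)O[Si](C)(C)C(C)(C)C | intermediate
22 | trimethylammonium iodide of 21 | CON(C)C(=O)[C@@H]1CC(C[N+](C)(C)C)C(=O)[C@@H]2[C@H]1[C@@H]3O[C@H]2C/C(C)=C\CC[C@]3(C)O[Si](C)(C)C(C)(C)C.[I-] | intermediate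
23 | 12-methylene-11-ketone | CON(C)C(=O)[C@@H]1CC(=C)C(=O)[C@@H]2[C@H]1[C@@H]3O[C@H]2C/C(C)=C\CC[C@]3(C)O[Si](C)(C)C(C)(C)C | intermediate
24 | (12R)-12-methyl-11-ketone | CON(C)C(=O)[C@@H]1C[C@@H](C)C(=O)[C@@H]2[C@H]1[C@@H]3O[C@H]2C/C(C)=C\CC[C@]3(C)O[Si](C)(C)C(C)(C)C | intermediate
25 | 11-alcohol (OH, C12 methyl and C9 all cis), C14 Weinreb amide | CON(C)C(=O)[C@@H]1C[C@@H](C)[C@@H](O)[C@@H]2[C@H]1[C@@H]3O[C@H]2C/C(C)=C\CC[C@]3(C)O[Si](C)(C)C(C)(C)C | intermediate
26 | 14-acetyl 11-alcohol | CC(=O)[C@@H]1C[C@@H](C)[C@@H](O)[C@@H]2[C@H]1[C@@H]3O[C@H]2C/C(C)=C\CC[C@]3(C)O[Si](C)(C)C(C)(C)C | intermediate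
27 | 14-isopropenyl 11-alcohol | C=C(C)[C@@H]1C[C@@H](C)[C@@H](O)[C@@H]2[C@H]1[C@@H]3O[C@H]2C/C(C)=C\CC[C@]3(C)O[Si](C)(C)C(C)(C)C | intermediate
28 | 14-isopropenyl 11-acetate, C3 OTBS | C=C(C)[C@@H]1C[C@@H](C)[C@@H](OC(C)=O)[C@@H]2[C@H]1[C@@H]3O[C@H]2C/C(C)=C\CC[C@]3(C)O[Si](C)(C)C(C)(C)C | intermediate
29 | B-(C16-alkyl)-9-borabicyclo[3.3.1]nonane from 28 | C1CC2CCCC(C1)B2C[C@H](C)[C@@H]1C[C@@H](C)[C@@H](OC(C)=O)[C@@H]2[C@H]1[C@@H]3O[C@H]2C/C(C)=C\CC[C@]3(C)O[Si](C)(C)C(C)(C)C | intermediate
30 | C16 primary alcohol (15R), 11-acetate, C3 OTBS | OC[C@H](C)[C@@H]1C[C@@H](C)[C@@H](OC(C)=O)[C@@H]2[C@H]1[C@@H]3O[C@H]2C/C(C)=C\CC[C@]3(C)O[Si](C)(C)C(C)(C)C | intermediate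
31 | hydroxy acetate diol (C16–OH, C3–OH, 11-OAc) | OC[C@H](C)[C@@H]1C[C@@H](C)[C@@H](OC(C)=O)[C@@H]2[C@H]1[C@@H]3O[C@H]2C/C(C)=C\CC[C@]3(C)O | intermediate
32 | C16 trifluoromethanesulfonate of 31 | O=S(=O)(OC[C@H](C)[C@@H]1C[C@@H](C)[C@@H](OC(C)=O)[C@@H]2[C@H]1[C@@H]3O[C@H]2C/C(C)=C\CC[C@]3(C)O)C(F)(F)F | intermediate
33 | target CNP0177382.3 (1S,2S,3S,9S,10R,11R,12R,14S,15R; 6Z) | CC(=O)O[C@H]1[C@@H]2[C@@H]3[C@@H](C[C@H]1C)[C@@H](C)CO[C@@]1(C)CC/C=C(/C)C[C@@H]2O[C@@H]31 | target

Total step count: 26. Longest linear sequence: 26 steps (from 1).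

Steps most likely to fail:

Step 17. The vinyl ketone may lose the C9 oxygen by β-elimination or polymerise during enolisation, and the amide-activated alkene may add too slowly, so that the silyloxy diene decomposes before it cyclises. The fallback sets out from 16 and comes back at 20, moving to ester activation with the amide installed after the ring formation. Wittig reaction of 16 with methyl (triphenylphosphoranylidene)acetate should give the (E)-enoate allylic alcohol F1. Dess–Martin oxidation should give the enoate vinyl ketone F2. TBSOTf/Et3N and gentle warming should then give the cycloadduct methyl ester F3, the enoate being a stronger, non-enolisable dienophile. Aminolysis of F3 with MeNH(OMe)·HCl and i-PrMgCl at −20 °C should return 20.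

Step 19. Hydrogen may be delivered to both faces of the exocyclic alkene, or a rhodium hydride may move the double bond into the ring and give the conjugated endocyclic enone. The fallback sets out from 23 and comes back at 25, reversing the order and avoiding a metal hydride. Luche reduction (NaBH4, CeCl3, MeOH, −78 °C) should attack C11 from the open lower face and give the 12-methylene allylic alcohol F4. Diimide (2-nitrobenzenesulfonyl hydrazide, Et3N) should then reduce only the 1,1-disubstituted alkene, from the lower face, which the new C11 hydroxyl shields further on top, to give 25.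

Step 24. Two rotamers about C14–C15 may both react, so that boron adds to both alkene faces and C15 forms as a mixture. The fallback sets out from 28 and comes back at 30, replacing substrate control by catalyst control. Copper-hydride-catalysed hydroboration (CuCl, NaOt-Bu, the matched enantiomer of DTBM-SEGPHOS, pinacolborane) should give the (15S)-pinacol boronate F5. Oxidation with NaBO3 should give 30.

Further compounds
F1 | step 17 | methyl (E)-enoate at C2 (C1=C14), 9-(2-hydroxybut-3-enyl) oxonene | COC(=O)/C=C/[C@@H]1O[C@H](CC(O)C=C)C/C(C)=C\CC[C@]1(C)O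
F2 | step 17 | enoate vinyl ketone (9-(2-oxobut-3-enyl)) | COC(=O)/C=C/[C@@H]1O[C@H](CC(=O)C=C)C/C(C)=C\CC[C@]1(C)O
F3 | step 17 | tricyclic cycloadduct methyl ester (C11 OTBS enol ether, C3 OTBS) | COC(=O)[C@@H]1CC=C(O[Si](C)(C)C(C)(C)C)[C@@H]2[C@H]1[C@@H]3O[C@H]2C/C(C)=C\CC[C@]3(C)O[Si](C)(C)C(C)(C)C
F4 | step 19 | 12-methylene 11-alcohol (C14 Weinreb amide, C3 OTBS) | CON(C)C(=O)[C@@H]1CC(=C)[C@@H](O)[C@@H]2[C@H]1[C@@H]3O[C@H]2C/C(C)=C\CC[C@]3(C)O[Si](C)(C)C(C)(C)C
F5 | step 24 | (15S)-C16 pinacol boronate of 28 | CC1(C)OB(C[C@H](C)[C@@H]2C[C@@H](C)[C@@H](OC(C)=O)[C@@H]3[C@H]2[C@@H]4O[C@H]3C/C(C)=C\CC[C@]4(C)O[Si](C)(C)C(C)(C)C)OC1(C)C
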